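**Retrosynthetic overview**
1. Feature: ring A (the acyl half) and ring B (the phenol–acid half) are the same arene. Each has the carboxyl carbon on C1, oxygen on C2 and C4 with C3–H between them, C5–H, and the 2-oxoheptyl chain on C6.
2. First cut: the depside bond between the ring A carbonyl carbon and O4 of ring B. This gives acid 23 and phenol 25, both drawn from one monomer, keto ester 21.
3. Second cut (key): ring bonds C1–C2 and C5–C6. C2–C5 with their oxygens are 1,1-dimethoxy-3-silyloxybutadiene 13. C1 and C6 with the ester and the chain are 2-alkynoate 7, whose ketone travels as the silyl ether of the racemic alcohol.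
4. Ynoate 7 comes from hexanal, propargyl bromide and methyl chloroformate; diene 13 comes from acetyl chloride and 1,1-dichloroethene.
5. Ring order: one benzannulation (step 7) makes the only ring type. The batch is later divided into ring A and ring B, which are joined in step 15 and unmasked in step 16.

Key step: step 7

Remark: the target has no stereocentre. The carbinol carbon carried from step 1 to step 10 is racemic and is erased in step 11. Keto acids 23, 24 and 27 are drawn in the open keto-acid form.

**Route**

Step 1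
Reactants: 1 hexanal; 2 propargyl bromide
Product: 4 non-1-yn-4-ol (racemic), via allenylzinc bromide 3 (not isolated)
Conditions: Zn dust, THF, 0 °C → rt; 1 M aq. HCl quench
Reagents that add atoms: none
Why: Barbier-type propargylation, in which zinc inserts into 2 to give allenylzinc 3, which adds to the aldehyde through a cyclic SE2′ transition state and should deliver the homopropargylic alcohol; the new carbinol centre is deliberately racemic because step 11 oxidises it away.

Step 2
Reactants: 4 non-1-yn-4-ol
Product: 5 tert-butyl(dimethyl)(non-1-yn-4-yloxy)silane (racemic)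
Conditions: TBSCl, imidazole, DMF, rt
Reagents that add atoms: tert-butyldimethylsilyl chloride, CC(C)(C)[Si](C)(C)Cl
Why: Standard imidazole-promoted silylation of a secondary alcohol, which masks the hydroxyl against n-BuLi in step 3 and keeps it from attacking the ester once the arene is built.

Step 3
Reactants: 5 tert-butyl(dimethyl)(non-1-yn-4-yloxy)silane
Product: 7 methyl 5-(tert-butyldimethylsilyloxy)dec-2-ynoate (racemic), via lithium acetylide 6 (not isolated)
Conditions: n-BuLi, THF, −78 °C; ClCO2Me, −78 → 0 °C
Reagents that add atoms: methyl chloroformate, COC(=O)Cl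
Why: Deprotonation of the terminal alkyne (the only acidic C–H) and C-acylation of the lithium acetylide with a chloroformate is the routine entry to 2-alkynoates, and the silyl ether is inert to both reagents at low temperature.

Step 4
Reactants: 8 acetyl chloride; 9 1,1-dichloroethene
Product: 11 4,4-dichlorobut-3-en-2-one, via 4,4,4-trichlorobutan-2-one 10 (not isolated)
Conditions: AlCl3, CH2Cl2, 0 °C → rt; ice/aq. HCl; steam distillation
Reagents that add atoms: none
Why: Friedel–Crafts-type acylation of an alkene, in which the acylium ion attacks the CH2 terminus to give the chlorine-stabilised cation, chloride capture gives 10, and loss of HCl on distillation gives the conjugated β,β-dichloroenone.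

Step 5
Reactants: 11 4,4-dichlorobut-3-en-2-one
Product: 12 4,4-dimethoxybut-3-en-2-one
Conditions: NaOMe (2.1 equiv), MeOH, 0 °C → rt; distillation
Reagents that add atoms: sodium methoxide, [Na+].[O-]C
Why: Two consecutive conjugate addition–elimination events (vinylogous acyl substitution) replace both vinylic chlorides by methoxide and give the push–pull ketene acetal.

Step 6
Reactants: 12 4,4-dimethoxybut-3-en-2-one
Product: 13 1,1-dimethoxy-3-(trimethylsilyloxy)buta-1,3-diene
Conditions: TMSCl, Et3N, ZnCl2 (cat.), toluene, 40 °C; filtration, vacuum distillation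
Reagents that add atoms: trimethylsilyl chloride, C[Si](C)(C)Cl
Why: Soft enolisation and O-silylation of a methyl ketone, as used to make 2-silyloxydienes from enones; the CH3 group carries the only enolisable hydrogens, so a single cross-conjugated diene can form.

Step 7
Reactants: 7 methyl 5-(tert-butyldimethylsilyloxy)dec-2-ynoate; 13 1,1-dimethoxy-3-(trimethylsilyloxy)buta-1,3-diene
Product: 16 methyl 6-[2-(tert-butyldimethylsilyloxy)heptyl]-4-hydroxy-2-methoxybenzoate (racemic), via cyclohexadiene cycloadduct 14 (not isolated), via aryl trimethylsilyl ether 15 (not isolated)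
Conditions: 13 (2.5 equiv), neat, sealed tube, Ar, 125 °C; then 0.1 M aq. HCl/THF, 0 °C
Reagents that add atoms: none
Why: The electron-rich diene and the electron-poor alkyne combine in a normal-electron-demand, strongly asynchronous [4+2] cycloaddition in which the unsubstituted CH2 terminus of 13 engages the β-carbon of 7 and the acetal carbon closes onto the α-carbon, so the C5–C6 and C1–C2 bonds of the future arene arise in one intermolecular event. The closest known reaction type is the thermal Diels–Alder benzannulation of 1,1-dialkoxy-3-silyloxybutadienes with 2-alkynoates, which gives 6-alkyl-4-hydroxy-2-methoxybenzoates. The single six-membered ring is closed by this bimolecular cycloaddition to give 1,4-cyclohexadiene 14, which aromatises by 1,4-loss of methanol (acetal carbon and C5 methylene) to aryl silyl ether 15, and the brief acid wash then frees the C4 phenol while the hindered alkyl silyl ether stays. No new stereocentre results, since the ring of 14 has none and the racemic carbinol carbon is a spectator. Only regiocontrol is needed; it comes from matching the largest HOMO coefficient (the CH2 terminus, reinforced by all three oxygen donors) with the largest LUMO coefficient (the β-carbon of the ynoate), which puts the chain on C6 ortho to the ester and leaves O2 as methyl ether and O4 as free phenol.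

Step 8
Reactants: 16 methyl 6-[2-(tert-butyldimethylsilyloxy)heptyl]-4-hydroxy-2-methoxybenzoate
Product: 18 methyl 6-[2-(tert-butyldimethylsilyloxy)heptyl]-2,4-dihydroxybenzoate (racemic), via bis(dichloroboryl) aryl ether 17 (not isolated)
Conditions: BCl3 (2.5 equiv, 1 M in CH2Cl2), CH2Cl2, −78 → 0 °C; H2O quench
Reagents that add atoms: none
Why: Chelation-directed ether cleavage, in which BCl3 binds between the ester carbonyl and the ortho methoxy oxygen and chloride removes that methyl group by SN2 attack, while the methyl ester and the hindered secondary alkyl silyl ether should persist at or below 0 °C; doing this before the ketone is unveiled keeps the Lewis acid away from an enolisable 2-oxoalkyl benzoate.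

Step 9
Reactants: 18 methyl 6-[2-(tert-butyldimethylsilyloxy)heptyl]-2,4-dihydroxybenzoate
Product: 19 methyl 2,4-bis(benzyloxy)-6-[2-(tert-butyldimethylsilyloxy)heptyl]benzoate (racemic)
Conditions: BnBr (2.4 equiv), K2CO3, DMF, 60 °C
Reagents that add atoms: benzyl bromide, BrCc1ccccc1
Why: Williamson ether synthesis on both phenols; warming in DMF is needed for the hydrogen-bonded O2–H, and carbonate touches neither the ester nor the silyl ether.

Step 10
Reactants: 19 methyl 2,4-bis(benzyloxy)-6-[2-(tert-butyldimethylsilyloxy)heptyl]benzoate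
Product: 20 methyl 2,4-bis(benzyloxy)-6-(2-hydroxyheptyl)benzoate (racemic)
Conditions: HF·pyridine, pyridine/THF, 0 °C → rt; cold aq. NaHCO3; crude product taken on at once
Reagents that add atoms: none
Why: Fluoride-driven Si–O cleavage under buffered, weakly acidic conditions, chosen over basic fluoride sources so that no alkoxide forms next to the methyl ester; the doubly ortho-substituted ester should survive the short life of the neutral alcohol.

Step 11
Reactants: 20 methyl 2,4-bis(benzyloxy)-6-(2-hydroxyheptyl)benzoate
Product: 21 methyl 2,4-bis(benzyloxy)-6-(2-oxoheptyl)benzoate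
Conditions: Dess–Martin periodinane, CH2Cl2, 0 °C → rt
Reagents that add atoms: none
Why: Dess–Martin oxidation of a secondary alcohol under near-neutral conditions, which removes the only stereocentre; both phenols are capped as benzyl ethers, so the electron-rich ring offers nothing to the hypervalent iodine reagent.

Step 12
Reactants: 21 methyl 2,4-bis(benzyloxy)-6-(2-oxoheptyl)benzoate
Product: 23 2,4-bis(benzyloxy)-6-(2-oxoheptyl)benzoic acid, via potassium carboxylate 22 (not isolated)
Conditions: KOH, DMSO/H2O, 80 °C; then cold 1 M HCl to pH 3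
Reagents that add atoms: potassium hydroxide, [K+].[OH-]
Why: Saponification of a 2,6-disubstituted benzoate with poorly solvated hydroxide in aqueous DMSO, the usual answer to hindered aryl esters; carboxylate 22 is inert to the ketone enolate, and cold mild acidification avoids cyclodehydration of the keto acid.

Step 13
Reactants: 23 2,4-bis(benzyloxy)-6-(2-oxoheptyl)benzoic acid (part of the batch)
Product: 24 2,4-dihydroxy-6-(2-oxoheptyl)benzoic acid
Conditions: H2 (1 atm), 10% Pd/C, EtOAc, rt
Reagents that add atoms: none
Why: Catalytic hydrogenolysis of aryl benzyl ethers under neutral conditions at room temperature, which leaves the dialkyl ketone alone and spares the decarboxylation-prone resorcylic acid any heat or base.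

Step 14
Reactants: 24 2,4-dihydroxy-6-(2-oxoheptyl)benzoic acid
Product: 25 benzyl 2,4-dihydroxy-6-(2-oxoheptyl)benzoate
Conditions: BnBr (1.0 equiv), KHCO3, DMF, rt
Reagents that add atoms: benzyl bromide, BrCc1ccccc1
Why: Chemoselective SN2 O-alkylation of the carboxylate, since hydrogencarbonate ionises only the carboxylic acid and one equivalent of benzyl bromide should therefore esterify without etherifying the phenols.

Step 15
Reactants: 23 2,4-bis(benzyloxy)-6-(2-oxoheptyl)benzoic acid; 25 benzyl 2,4-dihydroxy-6-(2-oxoheptyl)benzoate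
Product: 26 benzyl 4-{[2,4-bis(benzyloxy)-6-(2-oxoheptyl)benzoyl]oxy}-2-hydroxy-6-(2-oxoheptyl)benzoate
Conditions: DCC, DMAP (cat.), CH2Cl2, 0 °C → rt
Reagents that add atoms: none
Why: Steglich esterification, in which DMAP passes the carbodiimide-activated acyl group on to the phenol; site selectivity rests on O4–H of 25 being free and unhindered, whereas O2–H is tied up in a hydrogen bond to the adjacent benzyl ester carbonyl.

Step 16
Reactants: 26 benzyl 4-{[2,4-bis(benzyloxy)-6-(2-oxoheptyl)benzoyl]oxy}-2-hydroxy-6-(2-oxoheptyl)benzoate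
Product: 27 4-{[2,4-dihydroxy-6-(2-oxoheptyl)benzoyl]oxy}-2-hydroxy-6-(2-oxoheptyl)benzoic acid (target)
Conditions: H2 (1 atm), 10% Pd/C, EtOAc, rt
Reagents that add atoms: none
Why: Global hydrogenolysis of two aryl benzyl ethers and one benzyl ester under neutral conditions, which should leave the depside aryl ester, both dialkyl ketones and the free acid untouched; the aprotic solvent avoids alcoholysis of the depside link.

**Compound list**
1 | hexanal | CCCCCC=O | starting material
2 | propargyl bromide (3-bromoprop-1-yne) | BrCC#C | starting material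
3 | propa-1,2-dienylzinc bromide (allenylzinc bromide) | C=C=C[Zn]Br | intermediate
4 | non-1-yn-4-ol (racemic) | CCCCCC(O)CC#C | intermediate
5 | tert-butyl(dimethyl)(non-1-yn-4-yloxy)silane (racemic) | CCCCCC(CC#C)O[Si](C)(C)C(C)(C)C | intermediate
6 | lithium acetylide of 5 (racemic) | CCCCCC(CC#C[Li])O[Si](C)(C)C(C)(C)C | intermediate
7 | methyl 5-(tert-butyldimethylsilyloxy)dec-2-ynoate (racemic) | CCCCCC(CC#CC(=O)OC)O[Si](C)(C)C(C)(C)C | intermediate
8 | acetyl chloride | CC(Cl)=O | starting material
9 | 1,1-dichloroethene | ClC(Cl)=C | starting material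
10 | 4,4,4-trichlorobutan-2-one | CC(=O)CC(Cl)(Cl)Cl | intermediate
11 | 4,4-dichlorobut-3-en-2-one | CC(=O)C=C(Cl)Cl | intermediate
12 | 4,4-dimethoxybut-3-en-2-one | CC(=O)C=C(OC)OC | intermediate
13 | 1,1-dimethoxy-3-(trimethylsilyloxy)buta-1,3-diene | COC(OC)=CC(=C)O[Si](C)(C)C | intermediate
14 | methyl 2-[2-(tert-butyldimethylsilyloxy)heptyl]-6,6-dimethoxy-4-(trimethylsilyloxy)cyclohexa-1,4-diene-1-carboxylate (racemic) | COC(=O)C1=C(CC(CCCCC)O[Si](C)(C)C(C)(C)C)CC(O[Si](C)(C)C)=CC1(OC)OC | intermediate
15 | methyl 6-[2-(tert-butyldimethylsilyloxy)heptyl]-2-methoxy-4-(trimethylsilyloxy)benzoate (racemic) | CCCCCC(Cc1cc(O[Si](C)(C)C)cc(OC)c1C(=O)OC)O[Si](C)(C)C(C)(C)C | intermediate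
16 | methyl 6-[2-(tert-butyldimethylsilyloxy)heptyl]-4-hydroxy-2-methoxybenzoate (racemic) | CCCCCC(Cc1cc(O)cc(OC)c1C(=O)OC)O[Si](C)(C)C(C)(C)C | intermediate
17 | methyl 6-[2-(tert-butyldimethylsilyloxy)heptyl]-2,4-bis(dichloroboryloxy)benzoate (racemic) | CCCCCC(Cc1cc(OB(Cl)Cl)cc(OB(Cl)Cl)c1C(=O)OC)O[Si](C)(C)C(C)(C)C | intermediate
18 | methyl 6-[2-(tert-butyldimethylsilyloxy)heptyl]-2,4-dihydroxybenzoate (racemic) | CCCCCC(Cc1cc(O)cc(O)c1C(=O)OC)O[Si](C)(C)C(C)(C)C | intermediate
19 | methyl 2,4-bis(benzyloxy)-6-[2-(tert-butyldimethylsilyloxy)heptyl]benzoate (racemic) | CCCCCC(Cc1cc(OCc2ccccc2)cc(OCc2ccccc2)c1C(=O)OC)O[Si](C)(C)C(C)(C)C | intermediate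
20 | methyl 2,4-bis(benzyloxy)-6-(2-hydroxyheptyl)benzoate (racemic) | CCCCCC(O)Cc1cc(OCc2ccccc2)cc(OCc2ccccc2)c1C(=O)OC | intermediate
21 | methyl 2,4-bis(benzyloxy)-6-(2-oxoheptyl)benzoate | CCCCCC(=O)Cc1cc(OCc2ccccc2)cc(OCc2ccccc2)c1C(=O)OC | intermediate
22 | potassium 2,4-bis(benzyloxy)-6-(2-oxoheptyl)benzoate | CCCCCC(=O)Cc1cc(OCc2ccccc2)cc(OCc2ccccc2)c1C(=O)[O-].[K+] | intermediate
23 | 2,4-bis(benzyloxy)-6-(2-oxoheptyl)benzoic acid | CCCCCC(=O)Cc1cc(OCc2ccccc2)cc(OCc2ccccc2)c1C(=O)O | intermediate
24 | 2,4-dihydroxy-6-(2-oxoheptyl)benzoic acid | CCCCCC(=O)Cc1cc(O)cc(O)c1C(=O)O | intermediate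
25 | benzyl 2,4-dihydroxy-6-(2-oxoheptyl)benzoate | CCCCCC(=O)Cc1cc(O)cc(O)c1C(=O)OCc1ccccc1 | intermediate
26 | benzyl 4-{[2,4-bis(benzyloxy)-6-(2-oxoheptyl)benzoyl]oxy}-2-hydroxy-6-(2-oxoheptyl)benzoate | CCCCCC(=O)Cc1cc(OC(=O)c2c(OCc3ccccc3)cc(OCc3ccccc3)cc2CC(=O)CCCCC)cc(O)c1C(=O)OCc1ccccc1 | intermediate
27 | 4-{[2,4-dihydroxy-6-(2-oxoheptyl)benzoyl]oxy}-2-hydroxy-6-(2-oxoheptyl)benzoic acid | CCCCCC(=O)Cc1cc(OC(=O)c2c(O)cc(O)cc2CC(=O)CCCCC)cc(O)c1C(=O)O | target

**Step count**
Total steps: 16.
Longest linear sequence: 13 (steps 1–3, then 7–16). The diene branch, steps 4–6, is of equal length.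

**Three steps most likely to fail**

Step 7 (key cycloaddition).
- Risk: the open-chain ketene-acetal diene may be consumed by hydrolysis, silyl migration or oligomerisation at the temperature that a β-alkyl ynoate demands. Cycloaddition would then stall.
- Fallback, setting out from 7 and returning at 18: replace the open-chain diene by a ring-locked s-cis diene and aromatise by cycloreversion instead of elimination (Alder–Rickert reaction). Commercial dimedone is bis-silylated (TMSOTf, Et3N, Et2O, 0 °C) to 5,5-dimethyl-1,3-bis(trimethylsilyloxy)cyclohexa-1,3-diene F1. Heating 7 with it neat at about 150 °C should give the bicyclo[2.2.2]octadiene adduct F2. This expels 2-methylpropene and leaves methyl 6-[2-(tert-butyldimethylsilyloxy)heptyl]-2,4-bis(trimethylsilyloxy)benzoate F3. The dilute acid wash used in step 7 removes both aryl silyl groups and gives 18, so step 8 is no longer needed.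

Step 10 (desilylation).
- Risk: the liberated secondary hydroxyl may attack the neighbouring methyl ester in a six-membered lactonisation before it can be oxidised.
- Fallback, setting out from 19 and returning at 23 (steps 10–12 are bypassed): remove the ester electrophile before the alcohol is freed. LiAlH4 (THF, 0 °C → rt) reduces 19 to {2,4-bis(benzyloxy)-6-[2-(tert-butyldimethylsilyloxy)heptyl]phenyl}methanol F4. TBAF in THF then gives 1-[3,5-bis(benzyloxy)-2-(hydroxymethyl)phenyl]heptan-2-ol F5. A Swern oxidation activates both hydroxyls before the base is added, so no lactol can intervene, and gives 2,4-bis(benzyloxy)-6-(2-oxoheptyl)benzaldehyde F6. Pinnick oxidation (NaClO2, NaH2PO4, 2-methylbut-2-ene, t-BuOH/H2O) converts the aldehyde into acid 23.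

Step 15 (depside coupling).
- Risk: the enol of the side-chain ketone may close onto the activated acyl group (enol-lactonisation). Acyl migration within the carbodiimide adduct may also occur. Either process could outrun intermolecular transfer to a weakly nucleophilic phenol.
- Fallback, setting out from 21 and returning at 26: mask the ring A ketone during activation. Ketalisation of 21 with 1,2-bis(trimethylsilyloxy)ethane and catalytic TMSOTf (CH2Cl2, −78 → −20 °C) gives methyl 2,4-bis(benzyloxy)-6-[(2-pentyl-1,3-dioxolan-2-yl)methyl]benzoate F7. KOH in DMSO/H2O at 100 °C gives 2,4-bis(benzyloxy)-6-[(2-pentyl-1,3-dioxolan-2-yl)methyl]benzoic acid F8. Carbodiimide coupling with 25 gives the ketal-protected depside F9. PPTS in wet acetone at 40 °C then releases the ketone and gives 26.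

**Further compounds**
F1 | step 7 | 5,5-dimethyl-1,3-bis(trimethylsilyloxy)cyclohexa-1,3-diene | CC1(C)CC(O[Si](C)(C)C)=CC(O[Si](C)(C)C)=C1
F2 | step 7 | methyl 3-[2-(tert-butyldimethylsilyloxy)heptyl]-8,8-dimethyl-1,5-bis(trimethylsilyloxy)bicyclo[2.2.2]octa-2,5-diene-2-carboxylate (mixture of diastereomers) | COC(=O)C1=C(CC(CCCCC)O[Si](C)(C)C(C)(C)C)C2C(O[Si](C)(C)C)=CC1(O[Si](C)(C)C)CC2(C)C
F3 | step 7 | methyl 6-[2-(tert-butyldimethylsilyloxy)heptyl]-2,4-bis(trimethylsilyloxy)benzoate (racemic) | CCCCCC(Cc1cc(O[Si](C)(C)C)cc(O[Si](C)(C)C)c1C(=O)OC)O[Si](C)(C)C(C)(C)C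
F4 | step 10 | {2,4-bis(benzyloxy)-6-[2-(tert-butyldimethylsilyloxy)heptyl]phenyl}methanol (racemic) | CCCCCC(Cc1cc(OCc2ccccc2)cc(OCc2ccccc2)c1CO)O[Si](C)(C)C(C)(C)C
F5 | step 10 | 1-[3,5-bis(benzyloxy)-2-(hydroxymethyl)phenyl]heptan-2-ol (racemic) | CCCCCC(O)Cc1cc(OCc2ccccc2)cc(OCc2ccccc2)c1CO
F6 | step 10 | 2,4-bis(benzyloxy)-6-(2-oxoheptyl)benzaldehyde | CCCCCC(=O)Cc1cc(OCc2ccccc2)cc(OCc2ccccc2)c1C=O
F7 | step 15 | methyl 2,4-bis(benzyloxy)-6-[(2-pentyl-1,3-dioxolan-2-yl)methyl]benzoate | CCCCCC1(Cc2cc(OCc3ccccc3)cc(OCc3ccccc3)c2C(=O)OC)OCCO1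
F8 | step 15 | 2,4-bis(benzyloxy)-6-[(2-pentyl-1,3-dioxolan-2-yl)methyl]benzoic acid | CCCCCC1(Cc2cc(OCc3ccccc3)cc(OCc3ccccc3)c2C(=O)O)OCCO1
F9 | step 15 | benzyl 4-({2,4-bis(benzyloxy)-6-[(2-pentyl-1,3-dioxolan-2-yl)methyl]benzoyl}oxy)-2-hydroxy-6-(2-oxoheptyl)benzoate | CCCCCC(=O)Cc1cc(OC(=O)c2c(OCc3ccccc3)cc(OCc3ccccc3)cc2CC2(CCCCC)OCCO2)cc(O)c1C(=O)OCc1ccccc1
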